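## Structural features

The target (C28H36O5) is a formyl-phloroglucinol meroterpenoid. A cyclopentene (C1–C5) is fused through C1/C5 to a cycloheptane (C1, C5–C10) that carries the C6–C7–C11 gem-dimethylcyclopropane and the tetrasubstituted C1=C10 alkene with C14. An O–C2'–C1'–C7' unit of a 3',5'-diformyl-4',6'-dihydroxyphenyl ring bridges C2 and C4, which closes a benzoxepine (O, C2', C1', C7', C4, C3, C2) and makes the core a bicyclo[4.2.1] system.

There are six stereocentres: C6/C7 (cis-cyclopropane), C5 (H5 trans to H6), the quaternary C4 (C15 on the face of C6, C7' on the face of H5), C2 (oxygen cis to C7', forced by the bridge) and C7' (isobutyl on the side of the one-carbon bridge C3). C5, C4 and C7' are contiguous; C2 and C4 are 1,3-related.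

The fragile elements are the C2–O allyl aryl ether next to the tetrasubstituted alkene (it ionises with acid), the cyclopropane next to C5, the two aldehydes flanked by phenols and, before formylation, a very electron-rich arene. The real difficulty is the congested C5–C4–C7' array: a quaternary carbon between a ring-fusion methine and a fully substituted benzylic methine, in a defined relative configuration, together with closure of the seven-membered ether.

The key step exploits that C4 is a cyclopentane carbon bearing one methyl (C15), one exocyclic carbon (C7') and the ring methylene C3. This is the pattern left when a 1-methylcyclohexene oxide (ring C1–C2–C3–C7'–C4–C5) contracts by a 1,2-shift of C3 from C7' to C4, with C7' expelled as the aldehyde that later becomes the benzylic carbon. A check of the configurations shows that a direct shift inverts C4, so the epoxide oxygen has to lie on the face of H5; a halide-relayed opening would invert twice and give the C4 epimer.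

## Logic of the disconnections

29 ⇒ 27 (through 28). Cut: the two aryl–CHO bonds at C3' and C5'. The aldehydes are the most sensitive groups and deactivate the ring, so they go on last; without them the arene is an electron-rich phloroglucinol ether that can stabilise a cation at C7' earlier. The forward step must formylate twice without acid damage to the C2–O allyl aryl ether, C1=C10 and the cyclopropane.

27 ⇒ 26. Cut: the two phenolic O–H bonds, replaced by O–CH2OMe. Acetal protection permits organolithium, hydride and Lewis-acid chemistry on the arene. The deprotection must be milder than ionisation of the allylic ether and must trap the formaldehyde equivalent.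

26 ⇒ 25. No skeletal bond is cut; C9'–C10' becomes C=C. This exposes the 2-methylallyl retron of an allylsilane addition. Forward, the 1,1-disubstituted alkene must be hydrogenated beside C1=C10 and the cyclopropane.

25 ⇒ 23 + 24. Cut: C7'–C8'. The aryl group places two ortho and one para oxygen donors on C7', so its cation forms easily; cutting while C7' is locked in the bridge removes the C7' stereocentre and the side chain together. The forward step must deliver carbon to the exo face of C7' (the side of C3).

23 ⇒ 22. Cut: C7'–H (carbinol to ketone). A C7' ketone has no α-hydrogen and cannot ionise, so it is the safe form of C7' during ring closure. Forward, a hindered aryl ketone must be reduced; the configuration is immaterial.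

22 ⇒ 21. Cut: C2–O, with transposition of C1=C10 to C1=C2 and a hydroxyl on C10. The bridge lets the phenol reach only C2 on the face of C7', so C2 needs no earlier stereocentre and the tetrasubstituted alkene forms regiospecifically. Forward, the C10–C1–C2 allyl cation must be captured by the phenol faster than it loses a proton, under acid that spares the acetals.

21 ⇒ 20. Cut: C10–C14. This leaves an enone; the methyl nucleophile must add 1,2 to C10 and ignore the aryl ketone.

20 ⇒ 19. Cut: the O–H at C2', back to O–CH2OMe. This restores a symmetric arene unit; forward, only the ortho acetal next to the ketone may be cleaved.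

19 ⇒ 18 ⇒ 14 + 16 (through 17). Cut: C7'–C1', after adjusting C7' to the carbinol level. The aldehyde delivered by the key step is the natural electrophile and the arene a symmetric nucleophile, so the terpenoid and aromatic halves separate. Forward, the aryl nucleophile must prefer the neopentyl aldehyde over the enone.

16 ⇒ 15. Cut: three O–CH2OMe bonds, leaving a commercial triphenol.

14 ⇒ 13 (key). Cut: C3–C4; reconnect C3–C7' and bridge C4/C7' with oxygen. The quaternary C4 becomes an epoxide carbon whose configuration is set by a face-selective epoxidation, and the cyclopentene becomes a cyclohexene that a cycloaddition can build. Forward, C3 must migrate with inversion at C4 faster than H7' shifts. For that reason 13 keeps C1 and C2 sp2: a saturated ring with an equatorial C2 oxygen cis to the epoxide would be held in the chair that aligns H7'.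

13 ⇒ 12. Cut: both C–O bonds of the epoxide. Forward, the peracid must choose C4=C7' over the enone and the face of H5.

12 ⇒ 10 (through 11). Cut: C1–C5 and C2–C3, and re-add HCl across C1=C2. Two rings open to an acyclic chain on the cis-cyclopropane; because C1 and C2 end sp2, the only selectivity required is the π-face at C5.

10 ⇒ 9 ⇒ 6 + 7 (through 8). Cut: C2–Cl to C2–OH, then C1–C2. The dienophile reduces to a methyl ketone and a formate ester; forward, the enolate must form at the methyl group.

6 ⇒ 5 ⇒ 3 + 4. Cut: C3=C7', then C4=C5. The diene reduces to a cyclopropane aldehyde and a three-carbon ylide; both olefinations must choose the aldehyde over the ketone and give the E trisubstituted alkene.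

3 ⇒ 1 (through 2). Reconnect the two carbonyl carbons (future C5 and C10) as the ring alkene of the chiral-pool terpene, which supplies C6 and C7.

## Other disconnections considered

Alternative 1: The cut removes both bonds from C5 to the seven-membered ring (C5–C1 and C5–C6), so the carbocycle reverts to a 2-methylphenyl group on C2 and C5 to a carbenoid carbon on C4, stored as the tosylhydrazone A2. Forward, base and a dirhodium tetracarboxylate such as Rh2(OAc)4 would decompose A2; arene cyclopropanation at the ipso–ortho bond remote from the methyl group and 6π ring opening would give the cycloheptatriene A1.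
- In its favour: one operation forms two C–C bonds, the cyclopentene and the seven-membered ring with C1=C10 and C14 in place. The benzoxepine with C2, C4 and C7' can be assembled first by flat aromatic chemistry. The carbenoid carbon has no α-hydrogen, so a 1,2-hydride shift is excluded.
- Against it here: A1 lacks the cyclopropane and has two extra alkenes. It would need site- and face-selective dimethylcyclopropanation of C6=C7 beside C8=C9 and C1=C10, then selective saturation of C8=C9, on a triene whose double bonds can migrate by 1,5-hydrogen shifts. The non-stabilised carbenoid could also attack the electron-rich dimethoxyarene or the C2–H bond next to oxygen. No chiral-pool input exists, so the three centres of A2 need asymmetric synthesis and C5, C6, C7 come later.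
- Comparison: structurally the order is reversed (ether bridge first, terpenoid ring last). Alternative 1 is better in that it avoids the late cationic ether closure and gets C1=C10 directly, and equal in that C4 is made early in both. Mechanistically both rest on a skeletal reorganisation whose outcome depends on alignment; the Buchner sequence is less predictable in site selectivity than the epoxide shift. Its key step forms more bonds, but the repair of A1 and the synthesis of A2 would probably make the route longer than 19 steps.

Alternative 2: The cut is the C2'–O bond. Forward, the C2 alkoxide of the fluoroarene A4 (KN(SiMe3)2 or Cs2CO3) would displace fluoride at C2', activated by the ortho and para formyl groups, and close the oxepane to the target dimethyl ether A3.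
- In its favour: the formyl groups are installed on a simple arene, so no electrophilic formylation of an acid-sensitive terpenoid is needed. On this point it is better than the chosen plan. Closure under basic conditions avoids an allyl cation and keeps a preformed C2 centre.
- Against it here: alkoxide and aldehydes are not innocent partners (hemiacetal formation, hydride transfer), and the two methoxy groups lower the electrophilicity of C2'. A4 needs a defined C2 allylic alcohol next to the tetrasubstituted alkene and a hexasubstituted arene on the neopentyl C7', so the C4/C7' problem is only moved. Turning A3 into 29 requires double O-demethylation with BBr3 or BCl3, which threatens the allyl aryl ether and the cyclopropane more than the acetal removal of the chosen plan.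
- Comparison: the same ring is closed through the other C–O bond, and the cyclopentane of A4 could come from the same ring contraction (13 → 14), so the two are equal on the core. The polar SNAr closure is mechanistically more predictable than cation capture, which is a point for the alternative. Step economy is about equal: two late steps are saved, but arene synthesis, a stereoselective C2 alcohol and a difficult demethylation are added.

Alternative 3: The cut is C1–C2. Forward, Rh2(OAc)4 or the bulkier Rh2(O2CCPh3)4 would decompose the diazoketone A6, and the carbenoid at C1 would insert into the C2–H bond next to the ether oxygen (1,5-insertion) to give the bridged ketone A5.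
- In its favour: a C–H bond α to oxygen is electronically activated, five-membered insertion is the preferred mode, and no functional handle is needed at C2. The ether bridge exists beforehand, so there is no late ring closure; on this point it is better than the chosen plan. The C10 ketone appears where the methyl group is needed.
- Against it here: the carbenoid carbon is flanked by C5–H, so a 1,2-hydride shift to the C1=C5 enone would be a fast competitor, and the cyclopropane, the isobutyl C–H bonds and the electron-rich arene are further competing sites. A6 requires the C4–C5 bond between the quaternary carbon and a preformed cyclopropane-fused cycloheptanone, with C4, C5 and C7' controlled, by an intermolecular step that the disconnection does not solve. After A5, methyl addition and dehydration must place the alkene at C1=C10 rather than at C9 or C14, a regiochemical question that the allylic transposition 21 → 22 avoids.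
- Comparison: the chosen plan makes the quaternary centre stereospecifically from an epoxide face, while the alternative must make it earlier by other means; the alternative is better on the ether and worse on C4. The selectivity risks (one C–H bond among several versus one migrating group among two) are comparable, so the two are equal on mechanism. With diazo transfer and fragment assembly the route would be as long or longer.

Key step: step 8

Remark on the chemistry: atoms carry the terpenoid numbering used above (C1–C15, C7' benzylic, C8'–C11' isobutyl, C1'–C6' arene); α is the face of the carbocycle that carries H5 and β the face that carries the C5–C6 bond; 1, 4, 7, 15 and 24 are taken to be commercial.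

## Route

Step 1
Reactants: 1 (+)-2-carene
Product: 3 (1S,3R)-2,2-dimethyl-3-(3-oxobutyl)cyclopropane-1-carbaldehyde (cis), via ozonide 2 (not isolated)
Conditions: O3, CH2Cl2, −78 °C; then Me2S, −78 °C → rt
Reagents that add atoms: ozone, [O-][O+]=O
Why: Ozonolysis (Criegee mechanism) with sulfide reduction of the ozonide cleaves the only C=C bond; no stereocentre is formed, the cis-cyclopropane (future C6, C7) is untouched, and the neutral work-up avoids epimerisation next to the formyl group.

Step 2
Reactants: 3 (1S,3R)-2,2-dimethyl-3-(3-oxobutyl)cyclopropane-1-carbaldehyde; 4 2-(triphenylphosphoranylidene)propanal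
Product: 5 (2E)-3-[(1S,3R)-2,2-dimethyl-3-(3-oxobutyl)cyclopropyl]-2-methylprop-2-enal
Conditions: toluene, 90 °C
Reagents that add atoms: none
Why: Wittig olefination with a formyl-stabilised ylide attacks only the aldehyde, is E-selective and needs no base, so the cis-cyclopropane cannot epimerise; the methyl group cis to the ring also blocks the homodienyl 1,5-hydrogen shift of the cis-alkenylcyclopropane on later heating.

Step 3
Reactants: 5 (2E)-3-[(1S,3R)-2,2-dimethyl-3-(3-oxobutyl)cyclopropyl]-2-methylprop-2-enal
Product: 6 4-{(1R,3S)-2,2-dimethyl-3-[(1E)-2-methylbuta-1,3-dien-1-yl]cyclopropyl}butan-2-one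
Conditions: Ph3PCH3Br, KN(SiMe3)2, THF, −78 → 0 °C (1.05 equiv of ylide)
Reagents that add atoms: methyltriphenylphosphonium bromide, C[P+](c1ccccc1)(c1ccccc1)c1ccccc1.[Br-]
Why: Wittig methylenation; with one equivalent of the non-stabilised ylide at low temperature the enal should react far faster than the methyl ketone, and the E trisubstituted alkene is not touched.

Step 4
Reactants: 6 4-{(1R,3S)-2,2-dimethyl-3-[(1E)-2-methylbuta-1,3-dien-1-yl]cyclopropyl}butan-2-one; 7 ethyl formate
Product: 9 (1Z)-1-hydroxy-5-{(1R,3S)-2,2-dimethyl-3-[(1E)-2-methylbuta-1,3-dien-1-yl]cyclopropyl}pent-1-en-3-one (enol of the β-keto aldehyde), via lithium enolate 8 (not isolated)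
Conditions: LiN(i-Pr)2, THF, −78 °C; then HCO2Et, −78 → 0 °C; aq. HCl
Reagents that add atoms: none
Why: Kinetic deprotonation of the methyl ketone at CH3 followed by crossed Claisen condensation with the non-enolisable formate installs C2; the product is a chelated enol and has no new stereocentre.

Step 5
Reactants: 9 (1Z)-1-hydroxy-5-{(1R,3S)-2,2-dimethyl-3-[(1E)-2-methylbuta-1,3-dien-1-yl]cyclopropyl}pent-1-en-3-one
Product: 10 (1E)-1-chloro-5-{(1R,3S)-2,2-dimethyl-3-[(1E)-2-methylbuta-1,3-dien-1-yl]cyclopropyl}pent-1-en-3-one
Conditions: PPh3, CCl4, CH2Cl2, 0 °C → rt
Reagents that add atoms: carbon tetrachloride, ClC(Cl)(Cl)Cl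
Why: The hydroxymethylene ketone is a vinylogous carboxylic acid and is converted into the vinylogous acid chloride under Appel conditions (oxyphosphonium, chloride addition–elimination), which are acid-free and spare the diene; the alkene geometry is immaterial because C1 and C2 become sp2 again in step 6.

Step 6
Reactants: 10 (1E)-1-chloro-5-{(1R,3S)-2,2-dimethyl-3-[(1E)-2-methylbuta-1,3-dien-1-yl]cyclopropyl}pent-1-en-3-one
Product: 12 tricyclic dienone (C10 ketone, C1=C2, C4(C15)=C7', cyclopropane C6–C7–C11, H5 trans to H6), via chloro cycloadduct 11 (not isolated)
Conditions: toluene (0.01 M), BHT, propylene oxide, 130 °C, sealed tube; then Et3N, rt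
Reagents that add atoms: none
Why: A type 1 intramolecular Diels–Alder reaction of the E-diene with the β-chlorovinyl ketone (an ynone equivalent) forms C1–C5 and C2–C3 and closes the six- and seven-membered rings, and E1cB loss of HCl then erases C1 and C2 as stereocentres, so endo/exo and dienophile geometry do not matter; the one centre kept, C5, should be set by the diene adding with its bulk (C4 onwards) on the side of the forming cycloheptane remote from C11 and its syn methyl group, which gives H5 trans to H6.

Step 7
Reactants: 12 tricyclic dienone
Product: 13 epoxy enone (4,7'-epoxide of 12, oxygen α, on the face of H5)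
Conditions: mCPBA, NaHCO3, CH2Cl2, −20 → 0 °C
Reagents that add atoms: 3-chloroperoxybenzoic acid, O=C(OO)c1cccc(Cl)c1
Why: Prilezhaev epoxidation is chemoselective for the electron-rich trisubstituted C4=C7' bond over the enone; allylic strain with C15 and C10 should hold the C5–C6 bond perpendicular to the ring on the β face, so the peracid adds from the α face and both new centres (C4, C7') carry oxygen on the side of H5.

Step 8
Reactants: 13 epoxy enone
Product: 14 enone aldehyde (cyclopentene C1–C5 with C1=C2, C10 ketone, quaternary C4 bearing C15 cis to C6 and the formyl carbon C7' cis to H5)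
Conditions: MeAl(OAr)2 (2.2 equiv; Ar = 4-bromo-2,6-di-tert-butylphenyl; from Me3Al and 2 ArOH), CH2Cl2, −78 °C; then aq. NaF
Reagents that add atoms: none
Why: The aluminium centre binds the epoxide oxygen, the tertiary C4–O bond lengthens, and the ring bond C7'–C3 migrates to C4 anti to the departing oxygen while C7'–O becomes the aldehyde; the closest known reaction type is the Meinwald-type ring contraction of 1-alkylcyclohexene oxides to 1-alkylcyclopentanecarbaldehydes promoted by bulky methylaluminium bis(aryloxides). The cyclopentene ring C1–C5 is closed by this suprafacial 1,2-shift (ring contraction of the six-membered ring), not by a cyclisation. The new stereocentre C4 is controlled by the epoxide face set in step 7: inversion at C4 puts C3 on the β face, so C15 ends cis to C6 and C7' cis to H5, as in 29. The step needs migration of C3 to outrun the shift of H7' (which would give the C7' ketone) and proton loss to an allylic alcohol. The design of 13 answers this: with C1 and C2 sp2 the six-membered ring is nearly flat, the C7'–O–Al bond can stand perpendicular to the plane of the developing cation, and the bulky aryloxides disfavour the rotamer in which O–Al eclipses C15, so the ring bond C7'–C3 and not C7'–H is aligned with the empty orbital. A saturated precursor with sp3 C1 and C2 and an equatorial C2 oxygen cis to the epoxide would sit in the chair that aligns H7' instead (the known contrast between the two limonene 1,2-oxides) and was therefore not used. Shifts from C5 should not compete, because H5 lies in the ring plane and migration of C6 would not end in an oxocarbenium ion. A halide-free Lewis acid is required, since a halide relay would invert C4 twice and give the C4 epimer.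

Step 9
Reactants: 15 phloroglucinol
Product: 16 1,3,5-tris(methoxymethoxy)benzene
Conditions: NaH, MOMCl, DMF, 0 °C → rt
Reagents that add atoms: chloromethyl methyl ether, COCCl
Why: Threefold O-alkylation of the phenoxide (Williamson-type) gives acetal ethers that direct the later lithiation and are removable with mild acid.

Step 10
Reactants: 16 1,3,5-tris(methoxymethoxy)benzene; 14 enone aldehyde
Product: 18 C7' carbinol (2,4,6-tris(methoxymethoxy)phenyl added to C7', both C7' epimers), via aryllithium 17 (not isolated)
Conditions: n-BuLi, THF, 0 °C; then 14, −78 °C; aq. NH4Cl
Reagents that add atoms: none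
Why: Directed ortho-metalation between two OCH2OMe groups gives the aryllithium, which should add 1,2 to the neopentyl aldehyde much faster than to the hindered enone at low temperature; both C7' epimers are acceptable because C7' is oxidised next.

Step 11
Reactants: 18 C7' carbinol
Product: 19 aryl ketone (C7'=O between C4 and the 2,4,6-tris(methoxymethoxy)phenyl ring)
Conditions: Dess–Martin periodinane, NaHCO3, CH2Cl2, rt
Reagents that add atoms: none
Why: Dess–Martin oxidation of the hindered benzylic alcohol under buffered conditions; the ketone has no α-hydrogen, cannot ionise and deactivates the arene during the next three steps.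

Step 12
Reactants: 19 aryl ketone
Product: 20 2'-hydroxy-4',6'-bis(methoxymethoxy)phenyl ketone
Conditions: MgBr2·OEt2, Et2O/CH2Cl2, 0 °C → rt; aq. NH4Cl
Reagents that add atoms: none
Why: Chelation-assisted ether cleavage: magnesium bridges the ketone oxygen and an ortho OCH2OMe group and bromide removes the methoxymethyl group; the two ortho groups interchange by rotation about C7'–C1', the para group is not activated, and the magnesium phenoxide chelate should protect the second ortho group.

Step 13
Reactants: 20 2'-hydroxyaryl ketone
Product: 21 C10 tertiary allylic alcohol (C14 on C10, C1=C2 retained, both C10 epimers)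
Conditions: MeLi, CeCl3, THF, −78 °C; aq. NH4Cl
Reagents that add atoms: methyllithium, [Li]C
Why: 1,2-Addition of the organocerium reagent to the enone carbonyl installs C14 without enolisation or conjugate addition; the aryl ketone is shielded by two ortho substituents and deactivated as the chelated phenoxide, and the C10 configuration is irrelevant because C10 becomes sp2 in step 14.

Step 14
Reactants: 21 C10 tertiary allylic alcohol
Product: 22 bridged benzoxepinone (C2–O–C2' ether with oxygen α at C2, C1=C10, C7' ketone)
Conditions: camphorsulfonic acid (10 mol%), 4 Å molecular sieves, CH2Cl2, −20 → 0 °C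
Reagents that add atoms: none
Why: Acid ionises the tertiary allylic alcohol to the C10–C1–C2 allyl cation, and the phenol, held on the α face by C7', can reach only C2 and only from that face (intramolecular SN1' etherification); this closes the seven-membered ring, fixes C2 cis to C7' and leaves the tetrasubstituted C1=C10 alkene, while catalytic acid in an aprotic medium should spare the aryl acetals and any diene formed by proton loss can re-enter through the same cation.

Step 15
Reactants: 22 bridged benzoxepinone
Product: 23 bridged C7' alcohol (either C7' epimer)
Conditions: LiAlH4, THF, 0 °C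
Reagents that add atoms: none
Why: Hydride reduction of the aryl ketone; the configuration of the carbinol does not matter because it is ionised in step 16.

Step 16
Reactants: 23 bridged C7' alcohol; 24 trimethyl(2-methylallyl)silane
Product: 25 C7' 2-methylallyl compound (C7' configured as in 29)
Conditions: BF3·OEt2 (0.2 equiv), CH2Cl2, −78 °C
Reagents that add atoms: none
Why: The Lewis acid ionises the doubly ortho- and para-oxygenated benzylic alcohol to a strongly stabilised cation that the allylsilane captures at its γ-carbon (Hosomi–Sakurai-type SN1 allylation); in the rigid bicyclo[4.2.1] frame the nucleophile should approach the planar C7' from the exo side (the side of C3, anti to the C4–C5 bond) because the endo side is covered by H5 and the C1=C10 π face, which places the carbon chain as in 29, and the cation is too stabilised to trigger a Wagner–Meerwein shift at C4.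

Step 17
Reactants: 25 C7' 2-methylallyl compound
Product: 26 C7' isobutyl compound (4',6'-bis(methoxymethyl) ether of 27)
Conditions: H2 (3 atm), RhCl(PPh3)3 (5 mol%), benzene/EtOH, rt
Reagents that add atoms: none
Why: Homogeneous hydrogenation reduces the 1,1-disubstituted alkene and should leave the tetrasubstituted C1=C10 alkene, the cyclopropane and the allyl aryl ether untouched.

Step 18
Reactants: 26 C7' isobutyl bis(methoxymethyl) ether
Product: 27 4',6'-diol (deformyl target)
Conditions: HCl (3 M aq.), MeOH/THF, 40 °C
Reagents that add atoms: none
Why: Acid-catalysed acetal exchange removes both OCH2OMe groups far faster than the allyl aryl ether can ionise, and methanol traps the methoxymethyl cation as dimethoxymethane, which protects the electron-rich ring from hydroxymethylation.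

Step 19
Reactants: 27 4',6'-diol
Product: 29 target (CNP0388405.1), via bis(iminium) salt 28 (not isolated)
Conditions: POCl3, DMF, EtOAc, 0 °C → rt; then H2O, NaOAc, 50 °C
Reagents that add atoms: N,N-dimethylformamide, CN(C)C=O; water, O
Why: Vilsmeier–Haack formylation: the phloroglucinol-type ring should be attacked by the chloroiminium ion at both free positions (each ortho or para to three oxygens) and hydrolysis of the bis(iminium) salt gives the dialdehyde; no stereocentre is involved and the reagent is too weak an electrophile for the tetrasubstituted alkene.

## Compound list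

1 | (+)-2-carene, (1S,6R)-3,7,7-trimethylbicyclo[4.1.0]hept-2-ene | CC1=C[C@H]2[C@@H](CC1)C2(C)C | starting material
2 | secondary ozonide of 1 (1,2,4-trioxolane across the former C=C; acetal carbons unassigned; not isolated) | CC12CC[C@@H]3[C@H](C(OO1)O2)C3(C)C | intermediate
3 | (1S,3R)-2,2-dimethyl-3-(3-oxobutyl)cyclopropane-1-carbaldehyde | O=C[C@H]1[C@@H](CCC(C)=O)C1(C)C | intermediate
4 | 2-(triphenylphosphoranylidene)propanal | CC(C=O)=P(c1ccccc1)(c1ccccc1)c1ccccc1 | starting material
5 | (2E)-3-[(1S,3R)-2,2-dimethyl-3-(3-oxobutyl)cyclopropyl]-2-methylprop-2-enal | O=C/C(C)=C/[C@H]1[C@@H](CCC(C)=O)C1(C)C | intermediate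
6 | 4-{(1R,3S)-2,2-dimethyl-3-[(1E)-2-methylbuta-1,3-dien-1-yl]cyclopropyl}butan-2-one | C=C/C(C)=C/[C@H]1[C@@H](CCC(C)=O)C1(C)C | intermediate
7 | ethyl formate | CCOC=O | starting material
8 | lithium enolate of 6 (terminal enolate; not isolated) | C=C/C(C)=C/[C@H]1[C@@H](CCC(=C)[O-])C1(C)C.[Li+] | intermediate
9 | (1Z)-1-hydroxy-5-{(1R,3S)-2,2-dimethyl-3-[(1E)-2-methylbuta-1,3-dien-1-yl]cyclopropyl}pent-1-en-3-one | C=C/C(C)=C/[C@H]1[C@@H](CCC(=O)/C=C\O)C1(C)C | intermediate
10 | (1E)-1-chloro-5-{(1R,3S)-2,2-dimethyl-3-[(1E)-2-methylbuta-1,3-dien-1-yl]cyclopropyl}pent-1-en-3-one | C=C/C(C)=C/[C@H]1[C@@H](CCC(=O)/C=C/Cl)C1(C)C | intermediate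
11 | chloro cycloadduct: tricyclic C10 ketone with C2–Cl and C4=C7' (C1, C2 unassigned; H5 trans to H6; not isolated) | O=C1C2[C@H]([C@H]3[C@@H](CC1)C3(C)C)C(C)=CCC2Cl | intermediate
12 | tricyclic dienone: C10 ketone, C1=C2, C4(C15)=C7', cyclopropane C6–C7–C11, H5 trans to H6 | O=C1C=2[C@H]([C@H]3[C@@H](CC1)C3(C)C)C(C)=CCC2 | intermediate
13 | epoxy enone: 4,7'-epoxide of 12, oxygen on the face of H5 | O=C1C=2[C@H]([C@H]3[C@@H](CC1)C3(C)C)[C@@]4(C)O[C@H]4CC2 | intermediate
14 | enone aldehyde: cyclopentene C1–C5 (C1=C2) fused to the cyclopropane-bearing cycloheptanone; C4 bears C15 (cis to C6) and CHO (C7', cis to H5) | O=C1C=2[C@H]([C@H]3[C@@H](CC1)C3(C)C)[C@@](C)(C=O)CC2 | intermediate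
15 | phloroglucinol | Oc1cc(O)cc(O)c1 | starting material
16 | 1,3,5-tris(methoxymethoxy)benzene | COCOc1cc(OCOC)cc(OCOC)c1 | intermediate
17 | 2,4,6-tris(methoxymethoxy)phenyllithium (not isolated) | [Li]c1c(OCOC)cc(OCOC)cc1OCOC | intermediate
18 | C7' carbinol of 14 carrying the 2,4,6-tris(methoxymethoxy)phenyl group (both C7' epimers) | O=C1C=2[C@H]([C@H]3[C@@H](CC1)C3(C)C)[C@@](C)(C(O)c1c(OCOC)cc(OCOC)cc1OCOC)CC2 | intermediate
19 | aryl ketone (C7'=O) | O=C1C=2[C@H]([C@H]3[C@@H](CC1)C3(C)C)[C@@](C)(C(=O)c1c(OCOC)cc(OCOC)cc1OCOC)CC2 | intermediate
20 | 2'-hydroxy-4',6'-bis(methoxymethoxy)phenyl ketone | O=C1C=2[C@H]([C@H]3[C@@H](CC1)C3(C)C)[C@@](C)(C(=O)c1c(O)cc(OCOC)cc1OCOC)CC2 | intermediate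
21 | C10 tertiary allylic alcohol (C14 and OH on C10, C1=C2; both C10 epimers) | CC1(O)C=2[C@H]([C@H]3[C@@H](CC1)C3(C)C)[C@@](C)(C(=O)c1c(O)cc(OCOC)cc1OCOC)CC2 | intermediate
22 | bridged benzoxepinone: C2–O–C2' ether (oxygen cis to C7'), C1=C10, C7' ketone, 4',6'-bis(methoxymethoxy) | CC1=C2[C@H]([C@H]3[C@@H](CC1)C3(C)C)[C@]1(C)C[C@H]2Oc2cc(OCOC)cc(OCOC)c2C1=O | intermediate
23 | bridged C7' alcohol (either epimer) | CC1=C2[C@H]([C@H]3[C@@H](CC1)C3(C)C)[C@]1(C)C[C@H]2Oc2cc(OCOC)cc(OCOC)c2C1O | intermediate
24 | trimethyl(2-methylallyl)silane | CC(=C)C[Si](C)(C)C | starting material
25 | C7' 2-methylallyl compound (side chain exo, as in 29) | CC1=C2[C@H]([C@H]3[C@@H](CC1)C3(C)C)[C@]1(C)C[C@H]2Oc2cc(OCOC)cc(OCOC)c2[C@H]1CC(C)=C | intermediate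
26 | C7' isobutyl compound, 4',6'-bis(methoxymethyl) ether of 27 | CC1=C2[C@H]([C@H]3[C@@H](CC1)C3(C)C)[C@]1(C)C[C@H]2Oc2cc(OCOC)cc(OCOC)c2[C@H]1CC(C)C | intermediate
27 | 4',6'-diol (target without the two formyl groups) | CC1=C2[C@H]([C@H]3[C@@H](CC1)C3(C)C)[C@]1(C)C[C@H]2Oc2cc(O)cc(O)c2[C@H]1CC(C)C | intermediate
28 | 3',5'-bis(dimethyliminiomethyl) dichloride of 27 (not isolated) | CC1=C2[C@H]([C@H]3[C@@H](CC1)C3(C)C)[C@]1(C)C[C@H]2Oc2c(C=[N+](C)C)c(O)c(C=[N+](C)C)c(O)c2[C@H]1CC(C)C.[Cl-].[Cl-] | intermediate
29 | CNP0388405.1 | CC1=C2[C@H]([C@H]3[C@@H](CC1)C3(C)C)[C@]1(C)C[C@H]2Oc2c(C=O)c(O)c(C=O)c(O)c2[C@H]1CC(C)C | target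

## Step count and risk

Total step count: 19. Longest linear sequence: 18 steps (1 → 29 through steps 1–8 and 10–19); step 9 is a one-step branch.

Least certain steps:

Step 8 (key). The most likely failure is a shift of H7' instead of C3 (giving the C7' ketone) or proton loss from the C4 cation, if the aluminium-bound oxygen does not stay perpendicular to the cation plane. The fallback is a stepwise, halide-relayed semipinacol shift on the inverted epoxide, in which hydride cannot compete. It sets out from 13. Aqueous HClO4 in THF opens the epoxide at C4 with inversion to the trans-diol F1. MsCl/pyridine sulfonates only the secondary C7' hydroxyl, giving the mesylate F2. K2CO3/MeOH closes the inverted epoxide F3 (oxygen on the β face). LiBr in HMPA/benzene at 60 °C opens F3 at C4 with inversion to the lithium bromo alkoxide F4. In F4, H7' is syn to the C4–Br bond and cannot migrate, so C3 displaces bromide from the β face. Two inversions at C4 give the same configuration, and the sequence returns to the route at 14.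

Step 6. The cycloaddition may be too slow, so that 10 decomposes by HCl loss or polymerisation, or π-facial discrimination at C5 may be weak. The fallback uses a true alkynyl ketone, which reacts at lower temperature and needs no leaving group. It sets out from 9. Tf2O with 2,6-lutidine at −78 °C gives the (Z)-enol triflate F5, and Et3N eliminates triflic acid to the ynone F6. F6 should cyclise at or below 80 °C in toluene (or at rt with a cationic rhodium complex such as [Rh(cod)2]BF4) directly to the 1,4-diene, returning at 12.

Step 14. The allyl cation may lose a proton to cross-conjugated dienes or react intermolecularly before the phenol closes the seven-membered ring. The fallback forms the C2–O bond first by conjugate addition and introduces the alkene afterwards. It sets out from 20. Cs2CO3 in MeCN should give the oxa-Michael adduct F7. MeLi/CeCl3 at −78 °C adds to the C10 ketone to give the tertiary alcohol F8. Catalytic camphorsulfonic acid dehydrates F8 under equilibrating conditions to the tetrasubstituted alkene; the ether bridge is already in place. The sequence returns at 22.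

Step 16. The nucleophile may add to the endo face of the C7' cation, giving the C7' epimer. The fallback reverses the order in which carbon and hydrogen arrive at C7'. It sets out from 22. i-BuLi/CeCl3 at −78 °C adds to the ketone to give the tertiary alcohol F9. Et3SiH with BF3·OEt2 at −78 °C reduces the benzylic cation, so that hydride is the incoming group and the isobutyl group ends on the opposite side. Because the two sequences deliver the side chain from opposite faces, one of them must lead to the required epimer. The fallback returns at 26 and also saves the hydrogenation.

Step 19. The HCl released may ionise the allyl aryl ether or add to C1=C10, or the second formylation may stall on the deactivated ring. The fallback is anionic formylation at the protected stage. It sets out from 26. NBS (2 equiv) in MeCN at −30 °C should brominate the two free aryl positions to the dibromide F10. n-BuLi in THF at −78 °C followed by DMF gives the protected dialdehyde F11. Dilute HCl in MeOH removes the two acetals, which are now ortho to formyl groups on a deactivated ring. The sequence returns at 29.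

## Further compounds

F1 | step 8 | trans-diol from 13 (C4–OH β, C7'–OH α) | O=C1C=2[C@H]([C@H]3[C@@H](CC1)C3(C)C)[C@](C)(O)[C@@H](O)CC2
F2 | step 8 | C7' mesylate of F1 | O=C1C=2[C@H]([C@H]3[C@@H](CC1)C3(C)C)[C@](C)(O)[C@@H](OS(C)(=O)=O)CC2
F3 | step 8 | inverted epoxy enone (oxygen β, anti to H5) | O=C1C=2[C@H]([C@H]3[C@@H](CC1)C3(C)C)[C@]4(C)O[C@@H]4CC2
F4 | step 8 | lithium bromo alkoxide (C4–Br α, C7'–O β; not isolated) | O=C1C=2[C@H]([C@H]3[C@@H](CC1)C3(C)C)[C@@](C)(Br)[C@H]([O-])CC2.[Li+]
F5 | step 6 | (Z)-enol triflate of 9 | C=C/C(C)=C/[C@H]1[C@@H](CCC(=O)/C=C\OS(=O)(=O)C(F)(F)F)C1(C)C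
F6 | step 6 | 5-{(1R,3S)-2,2-dimethyl-3-[(1E)-2-methylbuta-1,3-dien-1-yl]cyclopropyl}pent-1-yn-3-one | C=C/C(C)=C/[C@H]1[C@@H](CCC(=O)C#C)C1(C)C
F7 | step 14 | oxa-Michael adduct of 20 (C2–O–C2' ether, C10 ketone, C1 unassigned) | O=C1C2[C@H]([C@H]3[C@@H](CC1)C3(C)C)[C@]1(C)C[C@H]2Oc2cc(OCOC)cc(OCOC)c2C1=O
F8 | step 14 | C10 tertiary alcohol of F7 (C1, C10 unassigned) | CC1(O)C2[C@H]([C@H]3[C@@H](CC1)C3(C)C)[C@]1(C)C[C@H]2Oc2cc(OCOC)cc(OCOC)c2C1=O
F9 | step 16 | C7' tertiary alcohol from 22 (isobutyl and OH on C7', configuration unassigned) | CC1=C2[C@H]([C@H]3[C@@H](CC1)C3(C)C)[C@]1(C)C[C@H]2Oc2cc(OCOC)cc(OCOC)c2C1(O)CC(C)C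
F10 | step 19 | 3',5'-dibromide of 26 | CC1=C2[C@H]([C@H]3[C@@H](CC1)C3(C)C)[C@]1(C)C[C@H]2Oc2c(Br)c(OCOC)c(Br)c(OCOC)c2[C@H]1CC(C)C
F11 | step 19 | 4',6'-bis(methoxymethyl) ether of 29 | CC1=C2[C@H]([C@H]3[C@@H](CC1)C3(C)C)[C@]1(C)C[C@H]2Oc2c(C=O)c(OCOC)c(C=O)c(OCOC)c2[C@H]1CC(C)C
A1 | alternative 1 | bridged cycloheptatriene (C1=C10, C8=C9, C6=C7) | CC1=C2[C@H](C=CC=C1)[C@]1(C)C[C@H]2Oc2cc(OC)cc(OC)c2[C@H]1CC(C)C
A2 | alternative 1 | benzoxepine-4-carbaldehyde tosylhydrazone with a 2-methylphenyl group on C2 | C[C@@]1(C=NNS(=O)(=O)c3ccc(C)cc3)C[C@H](c3ccccc3C)Oc2cc(OC)cc(OC)c2[C@H]1CC(C)C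
A3 | alternative 2 | 4',6'-dimethyl ether of 29 | CC1=C2[C@H]([C@H]3[C@@H](CC1)C3(C)C)[C@]1(C)C[C@H]2Oc2c(C=O)c(OC)c(C=O)c(OC)c2[C@H]1CC(C)C
A4 | alternative 2 | C2 allylic alcohol with a 2-fluoro-3,5-diformyl-4,6-dimethoxyphenyl group on C7' | CC1=C2[C@H]([C@H]3[C@@H](CC1)C3(C)C)[C@](C)(C[C@H]2O)[C@H](CC(C)C)c1c(F)c(C=O)c(OC)c(C=O)c1OC
A5 | alternative 3 | bridged C10 ketone (C1 unassigned) | O=C1C2[C@H]([C@H]3[C@@H](CC1)C3(C)C)[C@]1(C)C[C@H]2Oc2cc(OC)cc(OC)c2[C@H]1CC(C)C
A6 | alternative 3 | C1 diazo ketone attached through C5 to C4 of the benzoxepine | O=C1C(=[N+]=[N-])[C@H]([C@H]3[C@@H](CC1)C3(C)C)[C@]1(C)CCOc2cc(OC)cc(OC)c2[C@H]1CC(C)C
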